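**Retrosynthetic overview**
1. Target ⇒ diol 23: the two ring esters go on last (equatorial C6‑OH before axial C5‑OH); the C1' acetate goes on just before, on the only free hydroxyl.
2. Ring B (cyclopentanone, made last) ⇒ trans‑1,2 side chains on ring A, closed at C2–C3 by acylation of a sulfonyl carbanion, then desulfonylation.
3. C3a–C3 bond, C3a stereocentre and the exocyclic methylene ⇒ light‑driven fac‑Ir(ppy)3/Co(dmgH)2(py)Cl desaturative (phenylsulfonyl)methylation of the ring alkene (new reaction), run after the isopropenyl group has been converted into the oxirane.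
4. C7a–C1 bond with the C1 and C7a stereocentres ⇒ dianion Ireland–Claisen rearrangement of a tertiary allylic (S)‑3‑hydroxybutanoate (C1' bought).
5. The tertiary allylic alcohol ⇒ (R)‑carvone (ring A and C7 bought) by epoxidation, α'‑hydroxylation, reduction and selenide‑mediated epoxide‑to‑allylic‑alcohol transposition.

Assumption: (Z)‑3‑methylpent‑2‑enoic acid is bought as the pure Z isomer (otherwise ethyl pent‑2‑ynoate, Me2CuLi, then LiOH adds two steps); salts from simple deprotonations and radicals are treated as transient and are not numbered.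
Notation: monocycles keep carvone numbering (C1 former carbonyl carbon, C2 methyl‑bearing carbon, C7 that methyl, C5 the carbon carrying the C8(C9H2)(C10H3) side chain); bicycles use the octahydroinden‑2‑one numbering of the target (C1' = carbinol carbon on C1); β is the ring face of the C5 side chain (C7 in the bicycles), α the opposite face.

**Step 1**
Reactants: 1 (R)‑(−)‑carvone
Product: 2 carvone 2α,3α‑oxide [(1R,4R,6R)‑1‑methyl‑4‑(prop‑1‑en‑2‑yl)‑7‑oxabicyclo[4.1.0]heptan‑2‑one]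
Conditions: 30% H2O2, NaOH (cat.), MeOH, 0 °C
Reagents that add atoms: hydrogen peroxide OO
Why: Weitz–Scheffer nucleophilic epoxidation; hydroperoxide adds axially to C3 anti to the C5 isopropenyl group, so the oxirane forms on the α face (the known outcome for carvone).

**Step 2**
Reactants: 2 carvone 2α,3α‑oxide
Product: 3 6α‑hydroxycarvone 2α,3α‑oxide
Conditions: KN(SiMe3)2, THF, −78 °C; O2, P(OEt)3, −78 → −20 °C; AcOH
Reagents that add atoms: dioxygen O=O
Why: Enolate oxygenation with in‑situ phosphite reduction of the hydroperoxide; C6 is the only enolisable position and the enolate is attacked anti to the adjacent β‑isopropenyl group, giving the 6α‑alcohol.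

**Step 3**
Reactants: 3 6α‑hydroxycarvone 2α,3α‑oxide
Product: 4 2α,3α‑epoxy‑2β‑methyl‑5β‑(prop‑1‑en‑2‑yl)cyclohexane‑1α,6α‑diol
Conditions: LiBH(s‑Bu)3 (2.5 equiv), THF, −78 °C; H2O
Reagents that add atoms: none
Why: Trialkylborohydride reduction of an α,β‑epoxy ketone; the hindered hydride attacks the β face, anti to the oxirane oxygen and the C6 alkoxide, so the new C1 hydroxyl is α (all‑cis with O2 and O6).

**Step 4**
Reactants: 4 epoxy cis‑diol
Product: 5 1α,6α‑bis(tert‑butyldimethylsilyloxy)‑2α,3α‑epoxy‑2β‑methyl‑5β‑(prop‑1‑en‑2‑yl)cyclohexane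
Conditions: t‑BuMe2SiOTf, 2,6‑lutidine, CH2Cl2, −78 → 0 °C
Reagents that add atoms: tert‑butyldimethylsilyl trifluoromethanesulfonate CC(C)(C)[Si](C)(C)OS(=O)(=O)C(F)(F)F
Why: Silyl ether formation; the groups survive every later base, radical and reductive step and come off with fluoride in the presence of the oxirane.

**Step 5**
Reactants: 5 bis‑silyl epoxide
Product: 8 1α,6α‑bis(tert‑butyldimethylsilyloxy)‑2β‑methyl‑5β‑(prop‑1‑en‑2‑yl)cyclohex‑3‑en‑2α‑ol, via hydroxy selenide 6 (not isolated), via selenoxide 7 (not isolated)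
Conditions: (PhSe)2, NaBH4, EtOH, 78 °C; then 30% H2O2, pyridine, THF, 0 → 23 °C
Reagents that add atoms: sodium benzeneselenolate [Na+].[Se-]c1ccccc1 (into 6); hydrogen peroxide OO (into 7)
Why: Sharpless–Lauer epoxide‑to‑allylic‑alcohol transposition; PhSe− (made in the flask from (PhSe)2 and NaBH4) opens the oxirane trans‑diaxially at the less hindered C3, the selenoxide can only syn‑eliminate towards C4 and leaves as PhSeOH so that no reagent atom remains in 8, and the untouched C2–O bond keeps the tertiary alcohol α.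

**Step 6**
Reactants: 9 (S)‑3‑hydroxybutanoic acid
Product: 11 (S)‑3‑(trimethylsilyloxy)butanoyl chloride, via silyl ester 10 (not isolated)
Conditions: Me3SiCl (2.2 equiv), Et3N, CH2Cl2, 0 → 23 °C; (COCl)2, DMF (cat.), 0 → 23 °C; used crude
Reagents that add atoms: chlorotrimethylsilane C[Si](C)(C)Cl; oxalyl chloride O=C(Cl)C(=O)Cl
Why: Bis‑silylation followed by neutral conversion of the silyl ester into the acid chloride (Vilsmeier‑type activation); the bought (S) carbinol centre is not touched.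

**Step 7**
Reactants: 8 tertiary allylic alcohol; 11 (S)‑3‑(trimethylsilyloxy)butanoyl chloride
Product: 13 2α‑O‑[(S)‑3‑hydroxybutanoyl] ester of 8, via trimethylsilyl ether 12 (not isolated)
Conditions: n‑BuLi, THF, −78 °C; then 11, −78 → 0 °C; then K2CO3, MeOH, 0 °C
Reagents that add atoms: none
Why: O‑Acylation of the lithium alkoxide of the only free (tertiary) hydroxyl, then mild methanolysis of the labile trimethylsilyl ether; no stereocentre is involved.

**Step 8**
Reactants: 13 tertiary allylic (S)‑3‑hydroxybutanoate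
Product: 14 the same ester with the C5 side chain as (S)‑2‑methyloxiran‑2‑yl
Conditions: mCPBA (1.1 equiv), NaHCO3, CH2Cl2, 0 °C
Reagents that add atoms: 3‑chloroperoxybenzoic acid OOC(=O)c1cccc(Cl)c1
Why: Prilezhaev epoxidation; the 1,1‑disubstituted alkene reacts before the hindered ring alkene deactivated by its allylic ester, and in the rotamer with C8=C9 eclipsing C5–H the face turned to C6 is covered by the silyloxy group, so attack from the C4 side gives the (S)‑oxirane (substrate control from C5 and C6).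

**Step 9**
Reactants: 14 epoxy ester
Product: 17 methyl (2R,3S)‑3‑hydroxy‑2‑{1α,6α‑bis(tert‑butyldimethylsilyloxy)‑2‑methyl‑5β‑[(S)‑2‑methyloxiran‑2‑yl]cyclohex‑2‑en‑4α‑yl}butanoate, via silyl ketene acetal 15 (not isolated), via carboxylic acid 16 (not isolated)
Conditions: LiN(i‑Pr)2 (2.3 equiv), THF, −78 °C; Me3SiCl, −78 → 23 °C; aq. citric acid; then Me3SiCHN2, MeOH–PhMe, 0 °C
Reagents that add atoms: chlorotrimethylsilane C[Si](C)(C)Cl (into 15 only); (trimethylsilyl)diazomethane C[Si](C)(C)C=[N+]=[N-] (ester methyl of 17)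
Why: Dianion Ireland–Claisen rearrangement; the chelated alkoxide–enolate (carbinol carbon cis to OLi, geometry kept on silylation) rearranges through the boat transition state enforced by the α‑silyloxy groups, the new bond forms on the α face of C4 where the C2α–O bond breaks, and this sets C4 (later C7a) and the (R) centre beside the bought (S) carbinol.

**Step 10**
Reactants: 17 Claisen methyl ester; 18 iodomethyl phenyl sulfone
Product: 19 methyl (2R,3S)‑3‑hydroxy‑2‑{1α,6α‑bis(tert‑butyldimethylsilyloxy)‑2‑methylidene‑3β‑[(phenylsulfonyl)methyl]‑5β‑[(S)‑2‑methyloxiran‑2‑yl]cyclohexan‑4α‑yl}butanoate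
Conditions: 18 (1.5 equiv), fac‑Ir(ppy)3 (1 mol %), Co(dmgH)2(py)Cl (5 mol %), 2,6‑lutidine, MeCN, 450 nm LEDs, 23 °C
Reagents that add atoms: none
Why: Proposed new method: a redox‑neutral photoredox/Co(dmgH)2(py)Cl desaturative C‑alkylation (formal intermolecular carbon ene reaction) of an unactivated trisubstituted cycloalkene, in which excited fac‑Ir(ppy)3 reduces 18 to the electrophilic PhSO2CH2 radical, this adds to C3 of the only alkene left from the β face (anti to the C4 side chain), the tertiary C2 radical is intercepted by divalent cobalt and loses the most accessible hydrogen (C7 methyl) to give the exocyclic alkene, and the cobalt hydride is deprotonated and re‑oxidised by the oxidised iridium so that only HI (taken up by lutidine) is released; the closest known chemistry is photoredox atom‑transfer addition of sulfonylmethyl halides to alkenes and photoredox/Co(dmgH)2(py)Cl radical Heck‑type couplings with Hofmann‑selective hydrogen abstraction, not yet shown on a trialkyl cycloalkene.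

**Step 11**
Reactants: 19 sulfone ester
Product: 20 5α,6α‑bis(tert‑butyldimethylsilyloxy)‑1β‑[(S)‑1‑hydroxyethyl]‑4‑methylidene‑7β‑[(S)‑2‑methyloxiran‑2‑yl]‑3‑(phenylsulfonyl)‑3aα‑H,7aβ‑H‑octahydroinden‑2‑one (C3 epimers)
Conditions: LiN(i‑Pr)2 (3.3 equiv), THF, −78 → 0 °C; AcOH
Reagents that add atoms: none
Why: Intramolecular Claisen‑type (Dieckmann‑like) acylation; the α‑sulfonyl carbanion attacks the methyl ester on the trans‑diequatorial neighbouring chain (5‑exo‑trig) and the acidic β‑keto sulfone drives closure of trans‑fused ring B, while the C1'‑alkoxide shields C1 from deprotonation.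

**Step 12**
Reactants: 20 β‑keto sulfone
Product: 21 5α,6α‑bis(tert‑butyldimethylsilyloxy)‑1β‑[(S)‑1‑hydroxyethyl]‑4‑methylidene‑7β‑[(S)‑2‑methyloxiran‑2‑yl]‑3aα‑H,7aβ‑H‑octahydroinden‑2‑one
Conditions: SmI2 (2.5 equiv), THF–MeOH, −78 °C
Reagents that add atoms: none
Why: Reductive desulfonylation of a β‑keto sulfone by single‑electron transfer (samarium enolate protonated by methanol), which also removes the undefined C3 centre; the oxirane, alkene and silyl ethers are inert at −78 °C.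

**Step 13**
Reactants: 21 hydroxy ketone
Product: 22 C1' acetate of 21
Conditions: Ac2O, pyridine, DMAP (cat.), CH2Cl2, 0 °C
Reagents that add atoms: acetic anhydride CC(=O)OC(C)=O
Why: Acetylation by nucleophilic catalysis of the only free hydroxyl; C1' keeps the (S) configuration bought with 9.

**Step 14**
Reactants: 22 acetate
Product: 23 5α,6α‑diol (both silyl ethers removed)
Conditions: Bu4NF, AcOH (1:1), THF, 0 → 23 °C
Reagents that add atoms: none
Why: Fluoride desilylation buffered with acetic acid, so that neither β‑elimination of the β‑acetoxy ketone nor oxirane opening occurs.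

**Step 15**
Reactants: 23 diol; 24 (2Z)‑3‑methylpent‑2‑enoic acid
Product: 26 6α‑O‑[(2Z)‑3‑methylpent‑2‑enoyl] ester of 23, via mixed anhydride 25 (not isolated)
Conditions: 24, 2,4,6‑Cl3C6H2COCl, Et3N, THF, 23 °C; then 23, DMAP, PhMe, 0 → 23 °C
Reagents that add atoms: 2,4,6‑trichlorobenzoyl chloride O=C(Cl)c1c(Cl)cc(Cl)cc1Cl (into 25 only)
Why: Yamaguchi esterification under kinetic control; the equatorial C6 hydroxyl reacts before the axial allylic C5 hydroxyl (two syn‑axial hydrogens), and the mixed anhydride avoids acid‑chloride conditions that scramble the Z alkene.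

**Step 16**
Reactants: 26 mono‑ester; 27 (R)‑2‑methylbutanoic acid
Product: 29 target CNP0262178.2, via mixed anhydride 28 (not isolated)
Conditions: 27, 2,4,6‑Cl3C6H2COCl, Et3N, THF, 23 °C; then 26, DMAP, PhMe, 40 °C
Reagents that add atoms: 2,4,6‑trichlorobenzoyl chloride O=C(Cl)c1c(Cl)cc(Cl)cc1Cl (into 28 only)
Why: Yamaguchi esterification of the remaining axial allylic alcohol with the bought (R)‑acid; the mixed anhydride/DMAP conditions avoid ketene formation and keep the α‑stereocentre.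

**Compound list**
1 | (R)‑(−)‑carvone | CC1=CC[C@@H](C(C)=C)CC1=O | starting material
2 | carvone 2α,3α‑oxide, (1R,4R,6R) | C[C@@]12O[C@@H]1C[C@@H](C(C)=C)CC2=O | intermediate
3 | 6α‑hydroxycarvone 2α,3α‑oxide | C[C@@]12O[C@@H]1C[C@@H](C(C)=C)[C@H](O)C2=O | intermediate
4 | 2α,3α‑epoxy‑2β‑methyl‑5β‑(prop‑1‑en‑2‑yl)cyclohexane‑1α,6α‑diol | C[C@@]12O[C@@H]1C[C@@H](C(C)=C)[C@H](O)[C@@H]2O | intermediate
5 | 1α,6α‑bis(tert‑butyldimethylsilyl) ether of 4 | C[C@@]12O[C@@H]1C[C@@H](C(C)=C)[C@H](O[Si](C)(C)C(C)(C)C)[C@@H]2O[Si](C)(C)C(C)(C)C | intermediate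
6 | 1α,6α‑bis(tert‑butyldimethylsilyloxy)‑2β‑methyl‑3β‑(phenylselanyl)‑5β‑(prop‑1‑en‑2‑yl)cyclohexan‑2α‑ol | C[C@@]1(O)[C@@H]([Se]c2ccccc2)C[C@@H](C(C)=C)[C@H](O[Si](C)(C)C(C)(C)C)[C@@H]1O[Si](C)(C)C(C)(C)C | intermediate
7 | selenoxide of 6 (3β‑phenylseleninyl) | C[C@@]1(O)[C@@H]([Se](=O)c2ccccc2)C[C@@H](C(C)=C)[C@H](O[Si](C)(C)C(C)(C)C)[C@@H]1O[Si](C)(C)C(C)(C)C | intermediate
8 | 1α,6α‑bis(tert‑butyldimethylsilyloxy)‑2β‑methyl‑5β‑(prop‑1‑en‑2‑yl)cyclohex‑3‑en‑2α‑ol | C[C@@]1(O)C=C[C@@H](C(C)=C)[C@H](O[Si](C)(C)C(C)(C)C)[C@@H]1O[Si](C)(C)C(C)(C)C | intermediate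
9 | (S)‑3‑hydroxybutanoic acid | C[C@H](O)CC(=O)O | starting material
10 | trimethylsilyl (S)‑3‑(trimethylsilyloxy)butanoate | C[C@H](O[Si](C)(C)C)CC(=O)O[Si](C)(C)C | intermediate
11 | (S)‑3‑(trimethylsilyloxy)butanoyl chloride | C[C@H](O[Si](C)(C)C)CC(=O)Cl | intermediate
12 | 2α‑O‑[(S)‑3‑(trimethylsilyloxy)butanoyl] ester of 8 | C[C@@]1(OC(=O)C[C@H](C)O[Si](C)(C)C)C=C[C@@H](C(C)=C)[C@H](O[Si](C)(C)C(C)(C)C)[C@@H]1O[Si](C)(C)C(C)(C)C | intermediate
13 | 2α‑O‑[(S)‑3‑hydroxybutanoyl] ester of 8 | C[C@@]1(OC(=O)C[C@H](C)O)C=C[C@@H](C(C)=C)[C@H](O[Si](C)(C)C(C)(C)C)[C@@H]1O[Si](C)(C)C(C)(C)C | intermediate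
14 | 13 with the C5 side chain as (S)‑2‑methyloxiran‑2‑yl | C[C@@]1(OC(=O)C[C@H](C)O)C=C[C@@H]([C@@]2(C)CO2)[C@H](O[Si](C)(C)C(C)(C)C)[C@@H]1O[Si](C)(C)C(C)(C)C | intermediate
15 | bis(trimethylsilyl) ketene acetal of 14 (carbinol carbon cis to OSiMe3) | C[C@@]1(O/C(O[Si](C)(C)C)=C/[C@H](C)O[Si](C)(C)C)C=C[C@@H]([C@@]2(C)CO2)[C@H](O[Si](C)(C)C(C)(C)C)[C@@H]1O[Si](C)(C)C(C)(C)C | intermediate
16 | (2R,3S)‑3‑hydroxy‑2‑{1α,6α‑bis(tert‑butyldimethylsilyloxy)‑2‑methyl‑5β‑[(S)‑2‑methyloxiran‑2‑yl]cyclohex‑2‑en‑4α‑yl}butanoic acid | CC1=C[C@H]([C@@H](C(=O)O)[C@H](C)O)[C@@H]([C@@]2(C)CO2)[C@H](O[Si](C)(C)C(C)(C)C)[C@@H]1O[Si](C)(C)C(C)(C)C | intermediate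
17 | methyl ester of 16 | CC1=C[C@H]([C@@H](C(=O)OC)[C@H](C)O)[C@@H]([C@@]2(C)CO2)[C@H](O[Si](C)(C)C(C)(C)C)[C@@H]1O[Si](C)(C)C(C)(C)C | intermediate
18 | iodomethyl phenyl sulfone | ICS(=O)(=O)c1ccccc1 | starting material
19 | methyl (2R,3S)‑3‑hydroxy‑2‑{1α,6α‑bis(tert‑butyldimethylsilyloxy)‑2‑methylidene‑3β‑[(phenylsulfonyl)methyl]‑5β‑[(S)‑2‑methyloxiran‑2‑yl]cyclohexan‑4α‑yl}butanoate | C=C1[C@@H](CS(=O)(=O)c2ccccc2)[C@H]([C@@H](C(=O)OC)[C@H](C)O)[C@@H]([C@@]3(C)CO3)[C@H](O[Si](C)(C)C(C)(C)C)[C@@H]1O[Si](C)(C)C(C)(C)C | intermediate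
20 | 5α,6α‑bis(tert‑butyldimethylsilyloxy)‑1β‑[(S)‑1‑hydroxyethyl]‑4‑methylidene‑7β‑[(S)‑2‑methyloxiran‑2‑yl]‑3‑(phenylsulfonyl)‑3aα‑H,7aβ‑H‑octahydroinden‑2‑one (C3 epimers) | C=C1[C@H]2C(S(=O)(=O)c3ccccc3)C(=O)[C@@H]([C@H](C)O)[C@@H]2[C@@H]([C@@]4(C)CO4)[C@H](O[Si](C)(C)C(C)(C)C)[C@@H]1O[Si](C)(C)C(C)(C)C | intermediate
21 | 5α,6α‑bis(tert‑butyldimethylsilyloxy)‑1β‑[(S)‑1‑hydroxyethyl]‑4‑methylidene‑7β‑[(S)‑2‑methyloxiran‑2‑yl]‑3aα‑H,7aβ‑H‑octahydroinden‑2‑one | C=C1[C@H]2CC(=O)[C@@H]([C@H](C)O)[C@@H]2[C@@H]([C@@]3(C)CO3)[C@H](O[Si](C)(C)C(C)(C)C)[C@@H]1O[Si](C)(C)C(C)(C)C | intermediate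
22 | C1' acetate of 21 | C=C1[C@H]2CC(=O)[C@@H]([C@H](C)OC(C)=O)[C@@H]2[C@@H]([C@@]3(C)CO3)[C@H](O[Si](C)(C)C(C)(C)C)[C@@H]1O[Si](C)(C)C(C)(C)C | intermediate
23 | 1β‑[(S)‑1‑acetoxyethyl]‑5α,6α‑dihydroxy‑4‑methylidene‑7β‑[(S)‑2‑methyloxiran‑2‑yl]‑3aα‑H,7aβ‑H‑octahydroinden‑2‑one | C=C1[C@H]2CC(=O)[C@@H]([C@H](C)OC(C)=O)[C@@H]2[C@@H]([C@@]3(C)CO3)[C@H](O)[C@@H]1O | intermediate
24 | (2Z)‑3‑methylpent‑2‑enoic acid | OC(=O)/C=C(/C)CC | starting material
25 | (2Z)‑3‑methylpent‑2‑enoic 2,4,6‑trichlorobenzoic anhydride | O=C(OC(=O)/C=C(/C)CC)c1c(Cl)cc(Cl)cc1Cl | intermediate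
26 | 6α‑O‑[(2Z)‑3‑methylpent‑2‑enoyl] ester of 23 | C=C1[C@H]2CC(=O)[C@@H]([C@H](C)OC(C)=O)[C@@H]2[C@@H]([C@@]3(C)CO3)[C@H](OC(=O)/C=C(/C)CC)[C@@H]1O | intermediate
27 | (R)‑2‑methylbutanoic acid | CC[C@@H](C)C(=O)O | starting material
28 | (R)‑2‑methylbutanoic 2,4,6‑trichlorobenzoic anhydride | CC[C@@H](C)C(=O)OC(=O)c1c(Cl)cc(Cl)cc1Cl | intermediate
29 | (1R,3aS,5R,6S,7R,7aS)‑1‑[(1S)‑1‑acetoxyethyl]‑4‑methylidene‑5‑{[(2R)‑2‑methylbutanoyl]oxy}‑7‑[(2S)‑2‑methyloxiran‑2‑yl]‑2‑oxooctahydro‑1H‑inden‑6‑yl (2Z)‑3‑methylpent‑2‑enoate | C=C1[C@H]2CC(=O)[C@@H]([C@H](C)OC(C)=O)[C@@H]2[C@@H]([C@@]2(C)CO2)[C@H](OC(=O)/C=C(/C)CC)[C@@H]1OC(=O)[C@H](C)CC | target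

**Step count and risks**
Total steps: 16. Longest linear sequence: 15 (steps 1–5 and 7–16 from 1; step 6 is the single side‑branch step).

The three steps most likely to fail:

Step 10 (the new reaction). The radical must add to a hindered trisubstituted alkene, and the Co(dmgH)2(py)Cl‑mediated hydrogen abstraction must choose the methyl hydrogens over the ring hydrogens. Fallback with known chemistry: setting out from 17, an iodine‑atom‑transfer radical addition of 18 (Et3B, air, CH2Cl2, 0 °C) gives the tertiary iodide adduct F1. Dehydroiodination with DBU (PhMe, 80 °C) towards the methyl group, with separation from endocyclic isomers, comes back to the route at 19.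

Step 8 (oxirane configuration). Facial control at an isopropenyl group by neighbouring ring substituents is often modest, and the predicted sense rests on a conformational model. Fallback: the oxirane is then treated only as a mask for the alkene, and the epimer mixture is carried unchanged through steps 9–12. Setting out from 21 (as that mixture), deoxygenation with Cp2TiCl (from Cp2TiCl2 and Zn, THF, 23 °C) gives the isopropenyl hydroxy ketone F2. Epoxidation with VO(acac)2 and t‑BuOOH (CH2Cl2, 0 °C), delivered by the C1' hydroxyl that sits over the C7a‑side face of the alkene in the rigid trans‑fused bicycle, comes back at 21 as one epimer; the exocyclic methylene is out of reach of that hydroxyl.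

Step 9 (dianion Ireland–Claisen). The chelated enolate reacts in a stereochemically mismatched sense with respect to its own carbinol centre, and the ester is a crowded tertiary one, so low conversion or ketene loss is possible. Fallback: setting out from 14, the carbinol is protected (Et3SiCl, imidazole, CH2Cl2) as the triethylsilyl ether F3. A conventional non‑chelated Ireland–Claisen rearrangement (LiN(i‑Pr)2, THF–DMPU, Me3SiCl, −78 → 23 °C; conditions that place the α‑substituent cis to the silyloxy oxygen) goes through the silyl ketene acetal F4 to the silyl‑protected acid F5. Esterification with Me3SiCHN2 gives the methyl ester F6, and HF·pyridine/pyridine (THF, 0 °C) removes only the triethylsilyl group and comes back at 17.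

**Further compounds**
F1 | step 10 | methyl (2R,3S)‑3‑hydroxy‑2‑{1α,6α‑bis(tert‑butyldimethylsilyloxy)‑2‑iodo‑2‑methyl‑3β‑[(phenylsulfonyl)methyl]‑5β‑[(S)‑2‑methyloxiran‑2‑yl]cyclohexan‑4α‑yl}butanoate (C2 epimers) | CC1(I)[C@@H](CS(=O)(=O)c2ccccc2)[C@H]([C@@H](C(=O)OC)[C@H](C)O)[C@@H]([C@@]3(C)CO3)[C@H](O[Si](C)(C)C(C)(C)C)[C@@H]1O[Si](C)(C)C(C)(C)C
F2 | step 8 | 5α,6α‑bis(tert‑butyldimethylsilyloxy)‑1β‑[(S)‑1‑hydroxyethyl]‑4‑methylidene‑7β‑(prop‑1‑en‑2‑yl)‑3aα‑H,7aβ‑H‑octahydroinden‑2‑one | C=C1[C@H]2CC(=O)[C@@H]([C@H](C)O)[C@@H]2[C@@H](C(C)=C)[C@H](O[Si](C)(C)C(C)(C)C)[C@@H]1O[Si](C)(C)C(C)(C)C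
F3 | step 9 | triethylsilyl ether of 14 | C[C@@]1(OC(=O)C[C@H](C)O[Si](CC)(CC)CC)C=C[C@@H]([C@@]2(C)CO2)[C@H](O[Si](C)(C)C(C)(C)C)[C@@H]1O[Si](C)(C)C(C)(C)C
F4 | step 9 | trimethylsilyl ketene acetal of F3 (carbinol carbon cis to OSiMe3) | C[C@@]1(O/C(O[Si](C)(C)C)=C/[C@H](C)O[Si](CC)(CC)CC)C=C[C@@H]([C@@]2(C)CO2)[C@H](O[Si](C)(C)C(C)(C)C)[C@@H]1O[Si](C)(C)C(C)(C)C
F5 | step 9 | C3‑O‑triethylsilyl ether of acid 16 | CC1=C[C@H]([C@@H](C(=O)O)[C@H](C)O[Si](CC)(CC)CC)[C@@H]([C@@]2(C)CO2)[C@H](O[Si](C)(C)C(C)(C)C)[C@@H]1O[Si](C)(C)C(C)(C)C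
F6 | step 9 | C3‑O‑triethylsilyl ether of methyl ester 17 | CC1=C[C@H]([C@@H](C(=O)OC)[C@H](C)O[Si](CC)(CC)CC)[C@@H]([C@@]2(C)CO2)[C@H](O[Si](C)(C)C(C)(C)C)[C@@H]1O[Si](C)(C)C(C)(C)C
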